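The route rests on cutting the C3–C4 bond of the 14-membered carbocycle. The key step exploits the vicinal C3(OH)–C4(CH3)(OH) glycol, which sits in that ring well away from the seven-membered C16(=O)–O–C12 lactone. Samarium(II) couples a C3 aldehyde with a C4 methyl ketone and should create the bond, both carbinol centres and the macrocycle in one operation. The precursor is an open-chain keto aldehyde. It already carries C1 (auxiliary alkylation), the 7Z olefin (from nerylacetone), the (11S,12S)-epoxide (Sharpless epoxidation) and a C16 silyl ether instead of a reducible acrylate. After ring closure the C16 acid opens the epoxide at C12 with inversion to give the lactone.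

Key step: step 17

Remark (numbering): C1 is the ring CH bearing C15. C15(=C17H2)–C16 is the side chain, with C16 its oxygenated carbon (the future lactone carbonyl). C18, C19 and C20 are the methyls on C4, C8 and C12.
Remark (assumption): nerylacetone is used as the geometrically pure Z isomer.
Remark (stereochemistry): the temporary carbinol centre at C4 and the sulfone-bearing C14 are carried as epimer mixtures because later steps erase both. Their SMILES leave these centres undefined.

Step 1
Reactants: 1 nerylacetone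
Product: 2 (5Z)-6,10-dimethylundeca-5,9-dien-2-ol
Conditions: NaBH4, MeOH, 0 °C
Reagents that add atoms: none
Why: Borohydride carbonyl reduction parks the C4 ketone as a carbinol, so it can be released later by neutral oxidation rather than by the acid a ketal would need and the epoxide would not stand, and the new centre is erased in step 16.

Step 2
Reactants: 2 (5Z)-6,10-dimethylundeca-5,9-dien-2-ol
Product: 3 1-({[(5Z)-6,10-dimethylundeca-5,9-dien-2-yl]oxy}methyl)-4-methoxybenzene
Conditions: NaH, PMBCl, TBAI (cat.), THF–DMF, 0 °C to rt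
Reagents that add atoms: 4-methoxybenzyl chloride, COc1ccc(CCl)cc1
Why: Williamson ether synthesis gives a PMB ether that withstands selenium dioxide, titanium/peroxide, carbanions and amalgam, and that leaves under neutral oxidative conditions orthogonal to the silyl ether.

Step 3
Reactants: 3 1-({[(5Z)-6,10-dimethylundeca-5,9-dien-2-yl]oxy}methyl)-4-methoxybenzene
Product: 5 (2E,6Z)-10-[(4-methoxybenzyl)oxy]-2,6-dimethylundeca-2,6-dien-1-ol, via over-oxidised enal 4 (not isolated)
Conditions: SeO2 (cat.), t-BuOOH (decane), CH2Cl2, 0 °C to rt; then NaBH4, MeOH, 0 °C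
Reagents that add atoms: tert-butyl hydroperoxide, CC(C)(C)OO
Why: Riley allylic oxidation (ene reaction, then [2,3]-sigmatropic shift) should attack the most accessible terminal isopropylidene at its E-methyl group to give the E-allylic alcohol that becomes C13, and the borohydride finish returns over-oxidised material.

Step 4
Reactants: 5 (2E,6Z)-10-[(4-methoxybenzyl)oxy]-2,6-dimethylundeca-2,6-dien-1-ol
Product: 6 [(2S,3S)-3-{(3Z)-7-[(4-methoxybenzyl)oxy]-3-methyloct-3-en-1-yl}-2-methyloxiran-2-yl]methanol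
Conditions: Ti(OiPr)4 (cat.), L-(+)-diethyl tartrate (cat.), t-BuOOH (decane), 4 Å MS, CH2Cl2, −20 °C
Reagents that add atoms: tert-butyl hydroperoxide, CC(C)(C)OO
Why: In the Sharpless asymmetric epoxidation titanium binds the C13 hydroxyl, so only C11=C12 reacts and the 7Z olefin is left alone, and L-(+)-tartrate should give (11S,12S) as for other (E)-2-methylalk-2-en-1-ols.

Step 5
Reactants: 6 [(2S,3S)-3-{(3Z)-7-[(4-methoxybenzyl)oxy]-3-methyloct-3-en-1-yl}-2-methyloxiran-2-yl]methanol
Product: 7 (2R,3S)-2-(iodomethyl)-3-{(3Z)-7-[(4-methoxybenzyl)oxy]-3-methyloct-3-en-1-yl}-2-methyloxirane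
Conditions: PPh3, imidazole, I2, CH2Cl2, 0 °C, dark
Reagents that add atoms: iodine, II
Why: In this Appel-type (Garegg–Samuelsson) iodination iodide displaces the oxyphosphonium group at primary C13, imidazole keeps the medium neutral for the epoxide, and no stereocentre is touched (the C12 descriptor becomes R only through CIP priorities).

Step 6
Reactants: 8 3-methylbut-3-enoic acid; 9 (4R)-4-benzyl-1,3-oxazolidin-2-one
Product: 11 (4R)-4-benzyl-3-(3-methylbut-3-enoyl)-1,3-oxazolidin-2-one, via pivalic mixed anhydride 10 (not isolated)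
Conditions: PivCl, Et3N, THF, −20 °C; then LiCl, 9, −20 °C to rt
Reagents that add atoms: none
Why: The oxazolidinone is N-acylated through the pivalic mixed anhydride, and partial migration of the olefin into conjugation would not matter because both isomers give the same dienolate in step 7.

Step 7
Reactants: 11 (4R)-4-benzyl-3-(3-methylbut-3-enoyl)-1,3-oxazolidin-2-one; 12 tert-butyl bromoacetate
Product: 14 tert-butyl (3R)-3-{[(4R)-4-benzyl-2-oxo-1,3-oxazolidin-3-yl]carbonyl}-4-methylpent-4-enoate, via sodium Z-dienolate 13 (not isolated)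
Conditions: NaHMDS, THF, −78 °C; then 12, −78 to −40 °C; AcOH quench at −78 °C
Reagents that add atoms: none
Why: In this Evans asymmetric alkylation the chelated Z-dienolate should react at its α-carbon with the activated bromide on the face away from the benzyl group, which sets C1 as R, and the cold acidic quench prevents reconjugation.

Step 8
Reactants: 14 tert-butyl (3R)-3-{[(4R)-4-benzyl-2-oxo-1,3-oxazolidin-3-yl]carbonyl}-4-methylpent-4-enoate
Product: 15 tert-butyl (3R)-3-(hydroxymethyl)-4-methylpent-4-enoate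
Conditions: LiBH4, MeOH (1 equiv), Et2O, 0 °C
Reagents that add atoms: none
Why: In this reductive removal of the auxiliary, lithium borohydride attacks the activated imide carbonyl much faster than the hindered tert-butyl ester, so C14 emerges as a primary alcohol with C1 untouched.

Step 9
Reactants: 15 tert-butyl (3R)-3-(hydroxymethyl)-4-methylpent-4-enoate
Product: 17 tert-butyl (3R)-4-methyl-3-[(phenylsulfonyl)methyl]pent-4-enoate, via phenyl sulfide 16 (not isolated)
Conditions: PhSSPh, n-Bu3P, THF, rt; solvent change; then (NH4)6Mo7O24 (cat.), 30% H2O2, EtOH, 0 °C to rt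
Reagents that add atoms: diphenyl disulfide, c1ccc(SSc2ccccc2)cc1; hydrogen peroxide, OO
Why: Hata thioetherification (SN2 at primary C14) is followed by molybdate-catalysed peroxide oxidation, in which sulfur is oxidised far faster than the unactivated 1,1-disubstituted olefin.

Step 10
Reactants: 17 tert-butyl (3R)-4-methyl-3-[(phenylsulfonyl)methyl]pent-4-enoate
Product: 19 tert-butyl (3R)-4-(hydroxymethyl)-3-[(phenylsulfonyl)methyl]pent-4-enoate, via enal 18 (not isolated)
Conditions: SeO2, t-BuOOH (decane), CH2Cl2, rt; then CeCl3·7H2O, NaBH4, MeOH, 0 °C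
Reagents that add atoms: tert-butyl hydroperoxide, CC(C)(C)OO
Why: Riley allylic oxidation with a Luche finish should convert the isopropenyl methyl group into the C16 hydroxymethyl group, because the competing tertiary C1–H is hindered and flanked by two electron-withdrawing arms.

Step 11
Reactants: 19 tert-butyl (3R)-4-(hydroxymethyl)-3-[(phenylsulfonyl)methyl]pent-4-enoate
Product: 20 tert-butyl (3R)-4-({[tert-butyl(dimethyl)silyl]oxy}methyl)-3-[(phenylsulfonyl)methyl]pent-4-enoate
Conditions: TBSCl, imidazole, CH2Cl2, 0 °C to rt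
Reagents that add atoms: tert-butyldimethylsilyl chloride, CC(C)(C)[Si](C)(C)Cl
Why: Standard silylation of the primary allylic alcohol gives a TBS ether that keeps C16 at the non-reducible alcohol level through the samarium step.

Step 12
Reactants: 20 tert-butyl (3R)-4-({[tert-butyl(dimethyl)silyl]oxy}methyl)-3-[(phenylsulfonyl)methyl]pent-4-enoate
Product: 21 (3R)-4-({[tert-butyl(dimethyl)silyl]oxy}methyl)-3-[(phenylsulfonyl)methyl]pent-4-en-1-ol
Conditions: LiAlH4, Et2O, 0 °C
Reagents that add atoms: none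
Why: Hydride reduction takes the ester to the C3 primary alcohol, and sulfone, silyl ether and olefin are inert to LiAlH4 at this temperature.

Step 13
Reactants: 21 (3R)-4-({[tert-butyl(dimethyl)silyl]oxy}methyl)-3-[(phenylsulfonyl)methyl]pent-4-en-1-ol; 7 (2R,3S)-2-(iodomethyl)-3-{(3Z)-7-[(4-methoxybenzyl)oxy]-3-methyloct-3-en-1-yl}-2-methyloxirane
Product: 23 (3R)-3-(3-{[tert-butyl(dimethyl)silyl]oxy}prop-1-en-2-yl)-5-[(2S,3S)-3-{(3Z)-7-[(4-methoxybenzyl)oxy]-3-methyloct-3-en-1-yl}-2-methyloxiran-2-yl]-4-(phenylsulfonyl)pentan-1-ol, via dilithio dianion 22 (not isolated)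
Conditions: n-BuLi (2.1 equiv), THF–DMPU, −78 to −30 °C; then 7, −78 to −10 °C; H2O quench
Reagents that add atoms: none
Why: This is the alkylation of a sulfone-stabilised carbanion (SN2 at C13), in which the first equivalent of base stores the C3 hydroxyl as its alkoxide so no protecting group is needed, carbon is far more nucleophilic than the alkoxide, the tied-back oxirane eases the neopentyl-type hindrance, and the new C14 centre disappears in step 14.

Step 14
Reactants: 23 (3R)-3-(3-{[tert-butyl(dimethyl)silyl]oxy}prop-1-en-2-yl)-5-[(2S,3S)-3-{(3Z)-7-[(4-methoxybenzyl)oxy]-3-methyloct-3-en-1-yl}-2-methyloxiran-2-yl]-4-(phenylsulfonyl)pentan-1-ol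
Product: 24 (3R)-3-(3-{[tert-butyl(dimethyl)silyl]oxy}prop-1-en-2-yl)-5-[(2S,3S)-3-{(3Z)-7-[(4-methoxybenzyl)oxy]-3-methyloct-3-en-1-yl}-2-methyloxiran-2-yl]pentan-1-ol
Conditions: 6% Na(Hg), Na2HPO4, MeOH–THF, −20 to 0 °C
Reagents that add atoms: none
Why: Reductive desulfonylation proceeds by electron transfer from sodium amalgam under phosphate buffer, conditions that do not reduce isolated epoxides, PMB and silyl ethers or unconjugated olefins.

Step 15
Reactants: 24 (3R)-3-(3-{[tert-butyl(dimethyl)silyl]oxy}prop-1-en-2-yl)-5-[(2S,3S)-3-{(3Z)-7-[(4-methoxybenzyl)oxy]-3-methyloct-3-en-1-yl}-2-methyloxiran-2-yl]pentan-1-ol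
Product: 25 (3R)-3-(3-{[tert-butyl(dimethyl)silyl]oxy}prop-1-en-2-yl)-5-{(2S,3S)-3-[(3Z)-7-hydroxy-3-methyloct-3-en-1-yl]-2-methyloxiran-2-yl}pentan-1-ol
Conditions: DDQ, CH2Cl2–pH 7 buffer, 0 °C
Reagents that add atoms: none
Why: Oxidative PMB cleavage with DDQ (benzylic hydride abstraction, then hydrolysis) in buffered medium spares epoxide, silyl ether and olefins.

Step 16
Reactants: 25 (3R)-3-(3-{[tert-butyl(dimethyl)silyl]oxy}prop-1-en-2-yl)-5-{(2S,3S)-3-[(3Z)-7-hydroxy-3-methyloct-3-en-1-yl]-2-methyloxiran-2-yl}pentan-1-ol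
Product: 26 (3R)-3-(3-{[tert-butyl(dimethyl)silyl]oxy}prop-1-en-2-yl)-5-{(2S,3S)-2-methyl-3-[(3Z)-3-methyl-7-oxooct-3-en-1-yl]oxiran-2-yl}pentanal
Conditions: TPAP (cat.), NMO, 4 Å MS, CH2Cl2, rt
Reagents that add atoms: none
Why: Ley–Griffith oxidation turns the primary and the secondary carbinol into aldehyde and ketone in one neutral operation, merges the C4 epimers, and cannot epimerise C1, which is β to the aldehyde.

Step 17
Reactants: 26 (3R)-3-(3-{[tert-butyl(dimethyl)silyl]oxy}prop-1-en-2-yl)-5-{(2S,3S)-2-methyl-3-[(3Z)-3-methyl-7-oxooct-3-en-1-yl]oxiran-2-yl}pentanal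
Product: 28 (1R,3R,4S,7Z,11S,12S)-16-(tert-butyldimethylsilyloxy)-11,12-epoxycembra-7,15(17)-diene-3,4-diol, via samarium(III) diolate 27 (not isolated)
Conditions: SmI2 (3 equiv, 0.1 M in THF), THF, 0 °C, 26 added by syringe pump (final ca. 1 mM), no HMPA, no proton source; quench directly after addition with aq. NaHCO3/Rochelle salt
Reagents that add atoms: none
Why: Single-electron transfers from SmI2 give samarium(III) ketyls (the aldehyde first), the C3 ketyl carbon bonds to the samarium-bound C4 carbonyl carbon, and the bis-alkoxide 27 is then hydrolysed; the closest known reaction type is the samarium- or titanium-mediated intramolecular pinacol coupling of keto aldehydes to 14-membered carbocyclic 1,2-diols. The 14-membered ring closes in a 14-exo-trig mode (C3 radical onto the C4=O carbon), and pseudo-high dilution together with the bends that the 7Z olefin and the trans-epoxide put into the chain should favour it over oligomerisation. The relative configuration at C3/C4 should be set by the oxophilic metal, which holds both oxygens syn so that the ring arms C2 and C5 leave on the same side (ring-cis, 3R*,4S*). The absolute sense (3R,4S rather than 3S,4R) can only come from the folded macrocyclic transition state biased by the C1 side chain and the epoxide, and this facial selectivity is the accepted risk of the route. The epoxide, the allylic silyl ether and the three olefins must survive: no HMPA or proton source is present, C16 is at the alcohol level so no acrylate acceptor exists, and ketyl–olefin closure could only be 4-exo or 5-endo. Low-valent titanium is avoided because it deoxygenates epoxides.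

Step 18
Reactants: 28 (1R,3R,4S,7Z,11S,12S)-16-(tert-butyldimethylsilyloxy)-11,12-epoxycembra-7,15(17)-diene-3,4-diol
Product: 29 (1R,3R,4S,7Z,11S,12S)-16-(tert-butyldimethylsilyloxy)-11,12-epoxy-3,4-(isopropylidenedioxy)cembra-7,15(17)-diene
Conditions: 2,2-dimethoxypropane, PPTS (cat.), CH2Cl2, rt
Reagents that add atoms: 2,2-dimethoxypropane, COC(C)(C)OC
Why: Acid-catalysed transketalisation closes a dioxolane on the ring-cis glycol, which is needed because a free C3 hydroxyl would trap the C16 carbonyl as a six-membered lactol or lactone in step 20 and either hydroxyl could attack the activated epoxide in step 21.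

Step 19
Reactants: 29 (1R,3R,4S,7Z,11S,12S)-16-(tert-butyldimethylsilyloxy)-11,12-epoxy-3,4-(isopropylidenedioxy)cembra-7,15(17)-diene
Product: 30 (1R,3R,4S,7Z,11S,12S)-11,12-epoxy-3,4-(isopropylidenedioxy)cembra-7,15(17)-dien-16-ol
Conditions: TBAF, THF, 0 °C to rt
Reagents that add atoms: none
Why: Fluoride-induced desilylation frees the allylic alcohol, and epoxide and acetonide are inert to TBAF.

Step 20
Reactants: 30 (1R,3R,4S,7Z,11S,12S)-11,12-epoxy-3,4-(isopropylidenedioxy)cembra-7,15(17)-dien-16-ol
Product: 32 (1R,3R,4S,7Z,11S,12S)-11,12-epoxy-3,4-(isopropylidenedioxy)cembra-7,15(17)-dien-16-oic acid, via enal 31 (not isolated)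
Conditions: MnO2, CH2Cl2, rt; filter; then NaClO2, NaH2PO4, 2-methyl-2-butene, t-BuOH–H2O, 0 °C
Reagents that add atoms: sodium chlorite, [Na+].[O-]Cl=O
Why: Manganese dioxide oxidises only the allylic alcohol, and the Pinnick oxidation (chlorite plus hypochlorite scavenger) takes the crude enal to the acid without touching olefins or epoxide.

Step 21
Reactants: 32 (1R,3R,4S,7Z,11S,12S)-11,12-epoxy-3,4-(isopropylidenedioxy)cembra-7,15(17)-dien-16-oic acid
Product: 33 (1R,3R,4S,7Z,11S,12R)-11-hydroxy-3,4-(isopropylidenedioxy)cembra-7,15(17)-dien-16,12-olide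
Conditions: CSA (cat.), CH2Cl2 (ca. 2 mM), 0 °C to rt
Reagents that add atoms: none
Why: In this acid-catalysed epoxy-acid lactonisation (7-exo-tet) the carboxylic acid should attack the protonated epoxide at the more substituted C12 from the rear, so C12 inverts to R while the C11–O bond and its S configuration stay.

Step 22
Reactants: 33 (1R,3R,4S,7Z,11S,12R)-11-hydroxy-3,4-(isopropylidenedioxy)cembra-7,15(17)-dien-16,12-olide
Product: 34 (1R,3R,4S,7Z,11S,12R)-3,4,11-trihydroxycembra-7,15(17)-dien-16,12-olide (CNP0263298.1)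
Conditions: AcOH–H2O (4:1), 40 °C
Reagents that add atoms: none
Why: Mild acetal hydrolysis in aqueous acetic acid removes the acetonide, and this acid is too weak to move the hindered tertiary lactone onto O3 or to isomerise the 7Z olefin.

Compound list
1 | nerylacetone, (5Z)-6,10-dimethylundeca-5,9-dien-2-one | CC(C)=CCC/C(C)=C\CCC(C)=O | starting material
2 | (5Z)-6,10-dimethylundeca-5,9-dien-2-ol (C4 epimers) | CC(C)=CCC/C(C)=C\CCC(C)O | intermediate
3 | PMB ether of 2 | CC(C)=CCC/C(C)=C\CCC(C)OCc1ccc(OC)cc1 | intermediate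
4 | (2E,6Z)-10-[(4-methoxybenzyl)oxy]-2,6-dimethylundeca-2,6-dienal | O=C/C(C)=C/CC/C(C)=C\CCC(C)OCc1ccc(OC)cc1 | intermediate
5 | (2E,6Z)-10-[(4-methoxybenzyl)oxy]-2,6-dimethylundeca-2,6-dien-1-ol | OC/C(C)=C/CC/C(C)=C\CCC(C)OCc1ccc(OC)cc1 | intermediate
6 | (2S,3S)-epoxy alcohol (11S,12S) | OC[C@]1(C)O[C@H]1CC/C(C)=C\CCC(C)OCc1ccc(OC)cc1 | intermediate
7 | (2R,3S)-epoxy iodide (same spatial arrangement as 6) | IC[C@]1(C)O[C@H]1CC/C(C)=C\CCC(C)OCc1ccc(OC)cc1 | intermediate
8 | 3-methylbut-3-enoic acid | C=C(C)CC(=O)O | starting material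
9 | (4R)-4-benzyl-1,3-oxazolidin-2-one | O=C1N[C@H](Cc2ccccc2)CO1 | starting material
10 | 3-methylbut-3-enoic pivalic anhydride | C=C(C)CC(=O)OC(=O)C(C)(C)C | intermediate
11 | (4R)-4-benzyl-3-(3-methylbut-3-enoyl)-1,3-oxazolidin-2-one | C=C(C)CC(=O)N1[C@H](Cc2ccccc2)COC1=O | intermediate
12 | tert-butyl bromoacetate | CC(C)(C)OC(=O)CBr | starting material
13 | sodium (Z)-dienolate of 11 | [Na+].C=C(C)/C=C(\[O-])N1[C@H](Cc2ccccc2)COC1=O | intermediate
14 | tert-butyl (3R)-3-{[(4R)-4-benzyl-2-oxo-1,3-oxazolidin-3-yl]carbonyl}-4-methylpent-4-enoate | C=C(C)[C@@H](CC(=O)OC(C)(C)C)C(=O)N1[C@H](Cc2ccccc2)COC1=O | intermediate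
15 | tert-butyl (3R)-3-(hydroxymethyl)-4-methylpent-4-enoate | C=C(C)[C@@H](CC(=O)OC(C)(C)C)CO | intermediate
16 | tert-butyl (3R)-4-methyl-3-[(phenylsulfanyl)methyl]pent-4-enoate | C=C(C)[C@@H](CC(=O)OC(C)(C)C)CSc1ccccc1 | intermediate
17 | tert-butyl (3R)-4-methyl-3-[(phenylsulfonyl)methyl]pent-4-enoate | C=C(C)[C@@H](CC(=O)OC(C)(C)C)CS(=O)(=O)c1ccccc1 | intermediate
18 | tert-butyl (3R)-4-formyl-3-[(phenylsulfonyl)methyl]pent-4-enoate | C=C(C=O)[C@@H](CC(=O)OC(C)(C)C)CS(=O)(=O)c1ccccc1 | intermediate
19 | tert-butyl (3R)-4-(hydroxymethyl)-3-[(phenylsulfonyl)methyl]pent-4-enoate | C=C(CO)[C@@H](CC(=O)OC(C)(C)C)CS(=O)(=O)c1ccccc1 | intermediate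
20 | TBS ether of 19 | C=C(CO[Si](C)(C)C(C)(C)C)[C@@H](CC(=O)OC(C)(C)C)CS(=O)(=O)c1ccccc1 | intermediate
21 | (3R)-4-({[tert-butyl(dimethyl)silyl]oxy}methyl)-3-[(phenylsulfonyl)methyl]pent-4-en-1-ol | C=C(CO[Si](C)(C)C(C)(C)C)[C@@H](CCO)CS(=O)(=O)c1ccccc1 | intermediate
22 | O,C14-dilithio derivative of 21 | [Li+].[Li+].C=C(CO[Si](C)(C)C(C)(C)C)[C@@H](CC[O-])[CH-]S(=O)(=O)c1ccccc1 | intermediate
23 | coupled C14 sulfone (C4 and C14 epimers) | C=C(CO[Si](C)(C)C(C)(C)C)[C@@H](CCO)C(C[C@]1(C)O[C@H]1CC/C(C)=C\CCC(C)OCc1ccc(OC)cc1)S(=O)(=O)c1ccccc1 | intermediate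
24 | desulfonylated C3 alcohol, C4 PMB ether | C=C(CO[Si](C)(C)C(C)(C)C)[C@@H](CCO)CC[C@]1(C)O[C@H]1CC/C(C)=C\CCC(C)OCc1ccc(OC)cc1 | intermediate
25 | seco 3,4-diol | C=C(CO[Si](C)(C)C(C)(C)C)[C@@H](CCO)CC[C@]1(C)O[C@H]1CC/C(C)=C\CCC(C)O | intermediate
26 | seco keto aldehyde (1R,7Z,11S,12S), key-step precursor | C=C(CO[Si](C)(C)C(C)(C)C)[C@@H](CC=O)CC[C@]1(C)O[C@H]1CC/C(C)=C\CCC(C)=O | intermediate
27 | bis(diiodosamarium) 3,4-diolate of 28 | C=C(CO[Si](C)(C)C(C)(C)C)[C@@H]1CC[C@]2(C)O[C@H]2CC/C(C)=C\CC[C@](C)(O[Sm](I)I)[C@H](O[Sm](I)I)C1 | intermediate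
28 | macrocyclic (1R,3R,4S,7Z,11S,12S)-3,4-diol, key-step product | C=C(CO[Si](C)(C)C(C)(C)C)[C@@H]1CC[C@]2(C)O[C@H]2CC/C(C)=C\CC[C@](C)(O)[C@H](O)C1 | intermediate
29 | 3,4-acetonide of 28 | C=C(CO[Si](C)(C)C(C)(C)C)[C@@H]1CC[C@]2(C)O[C@H]2CC/C(C)=C\CC[C@]3(C)OC(C)(C)O[C@@H]3C1 | intermediate
30 | C16 allylic alcohol | C=C(CO)[C@@H]1CC[C@]2(C)O[C@H]2CC/C(C)=C\CC[C@]3(C)OC(C)(C)O[C@@H]3C1 | intermediate
31 | C16 enal | C=C(C=O)[C@@H]1CC[C@]2(C)O[C@H]2CC/C(C)=C\CC[C@]3(C)OC(C)(C)O[C@@H]3C1 | intermediate
32 | C16 epoxy acid | C=C(C(=O)O)[C@@H]1CC[C@]2(C)O[C@H]2CC/C(C)=C\CC[C@]3(C)OC(C)(C)O[C@@H]3C1 | intermediate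
33 | 16,12-lactone acetonide (11S,12R) | C=C1C(=O)O[C@]2(C)CC[C@@H]1C[C@H]3OC(C)(C)O[C@@]3(C)CC/C=C(/C)CC[C@@H]2O | intermediate
34 | CNP0263298.1, (1R,3R,4S,7Z,11S,12R)-3,4,11-trihydroxycembra-7,15(17)-dien-16,12-olide | C=C1C(=O)O[C@]2(C)CC[C@@H]1C[C@@H](O)[C@@](C)(O)CC/C=C(/C)CC[C@@H]2O | target

Total step count: 22. Longest linear sequence: 17 steps (steps 6–22). Steps 1–5 form the convergent branch.

Steps most likely to fail

Step 17. The failure processes are poor facial discrimination at C3/C4, premature reduction of the aldehyde, oligomerisation, and slow opening of the epoxide by samarium(III) iodide. The fallback separates ring closure from control of C3. It sets out from 26. The coupling is run without regard to C3, and 28 is taken on together with the 3-epimeric diol F1. Parikh–Doering oxidation of the secondary carbinol should merge both into the (4S)-4-hydroxy-3-ketone F2. Chelation-controlled reduction with Zn(BH4)2 delivers hydride from the methyl-bearing face of the five-membered zinc chelate. This should place C2 cis to C5 and return the route at 28.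

Step 13. The failure processes are sluggish substitution at the neopentyl-like C13, attack of the carbanion on iodine followed by reductive fragmentation of the epoxide, and silyl migration to the C3 alkoxide. The fallback replaces the substitution by a carbonyl addition. It sets out from 6 and 21.
- Parikh–Doering oxidation of 6 should give the non-enolisable epoxy aldehyde F3.
- Addition of dianion 22 at −78 °C with in situ acetylation should give the bis-acetate F4.
- Sodium amalgam, then K2CO3 in methanol (Julia–Lythgoe olefination), should give the (13E)-alkenol F5.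
- Diimide, generated from 2-nitrobenzenesulfonyl hydrazide, should saturate the only 1,2-disubstituted olefin and return the route at 24.

Step 21. The failure processes are attack at C11 (8-endo), participation of the C7=C8 π bond in opening of the activated epoxide, rearrangement of the epoxide to a ketone, and loss of the acetonide. The fallback makes the lactone C–O bond at the acyl carbon instead of at C12. It sets out from 32. Neutral hydrolysis in hot buffered water–dioxane has water as the overwhelming nucleophile at the tertiary carbon, with inversion, and should give the 11,12-dihydroxy acid F6. Shiina lactonisation (MNBA, DMAP, high dilution) should then acylate O12 and return the route at 33. A vicinal acyl shift should correct any acylation at O11.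

Further compounds
F1 | step 17 | (1R,3S,4S,7Z,11S,12S)-16-(tert-butyldimethylsilyloxy)-11,12-epoxycembra-7,15(17)-diene-3,4-diol | C=C(CO[Si](C)(C)C(C)(C)C)[C@@H]1CC[C@]2(C)O[C@H]2CC/C(C)=C\CC[C@](C)(O)[C@@H](O)C1
F2 | step 17 | (1R,4S,7Z,11S,12S)-16-(tert-butyldimethylsilyloxy)-11,12-epoxy-4-hydroxycembra-7,15(17)-dien-3-one | C=C(CO[Si](C)(C)C(C)(C)C)[C@@H]1CC[C@]2(C)O[C@H]2CC/C(C)=C\CC[C@](C)(O)C(=O)C1
F3 | step 13 | (2R,3S)-3-{(3Z)-7-[(4-methoxybenzyl)oxy]-3-methyloct-3-en-1-yl}-2-methyloxirane-2-carbaldehyde | O=C[C@]1(C)O[C@H]1CC/C(C)=C\CCC(C)OCc1ccc(OC)cc1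
F4 | step 13 | 3,13-bis-acetate of the 13-hydroxy-14-(phenylsulfonyl) adduct | C=C(CO[Si](C)(C)C(C)(C)C)[C@@H](CCOC(C)=O)C(C(OC(C)=O)[C@]1(C)O[C@H]1CC/C(C)=C\CCC(C)OCc1ccc(OC)cc1)S(=O)(=O)c1ccccc1
F5 | step 13 | (13E)-13,14-didehydro analogue of 24 | C=C(CO[Si](C)(C)C(C)(C)C)[C@@H](CCO)/C=C/[C@]1(C)O[C@H]1CC/C(C)=C\CCC(C)OCc1ccc(OC)cc1
F6 | step 21 | (1R,3R,4S,7Z,11S,12R)-11,12-dihydroxy-3,4-(isopropylidenedioxy)cembra-7,15(17)-dien-16-oic acid | C=C(C(=O)O)[C@@H]1CC[C@@](C)(O)[C@@H](O)CC/C(C)=C\CC[C@]2(C)OC(C)(C)O[C@@H]2C1
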